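All runs were computed with constants of no real substance, and the scatter is random.

The charge of Q was conserved, so at every moment each part of it was Q, J or something else, and I counted in fractions of that charge.

the same everywhere: Q 0.075 M; X 0.12 mM

|  | Z | remark | time |
|---|---|---|---|
| theta | 0.10 M | run made earlier |  |
| epsilon | 0.11 M | run made earlier |  |
| winter | 0.0980 M |  | 8.0 h |
| dusk | 0.120 M |  | 8.0 h |
| autumn | 0.140 M |  | 8.0 h |

| run | time / h | J / % | Q / % |
|---|---|---|---|
| theta | 0.667 | 8 | 40 |
| theta | 2.00 | 29 | 28 |
| theta | 4.00 | 38 | 16 |
| theta | 6.00 | 49 | 7 |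
| epsilon | 0.667 | 12 | 37 |
| epsilon | 2.00 | 28 | 24 |
| epsilon | 4.00 | 44 | 14 |
| epsilon | 6.00 | 51 | 8 |

(standard deviation of a reading: 1.5 percentage points)

- which of the two there is more of at the end, winter (L / J)
- which of the two there is more of at the end, dusk (L / J)
- which of the two there is more of at the end, autumn (L / J)
- amount of J at the end, in percent of the Q charged, winter
- amount of J at the end, in percent of the Q charged, dusk
- amount of J at the end, in percent of the Q charged, autumn



Dividing the rate of making J by the rate of making the remainder removes the clock, so I took the amounts themselves: N is J over what is neither Q nor J. At the last reading N was 1.11 in theta and 1.24 in epsilon. Dividing each by b, the Z charged per Q charged, gave 0.835 and 0.848, which agree, though over a small step in Z. Their mean is 0.842, and I called it s, the split number: a selectivity factor giving N per unit of b, with Q and X held at these charges.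

So each flask became one number, s·b. In winter it was 1.10, in dusk 1.35, in autumn 1.57. Each stood above one, so by this reckoning J exceeded the remainder in each flask, and L, as part of that remainder, stayed below J.

Continuing the last ratio of Q readings left about 3.82% of Q at 8.0 h. Taking that Q for all three flasks, my J was then 50.4% in winter, 55.2% in dusk and 58.8% in autumn.

Was one number enough? Not quite: at 4.00 h the same mean was 0.667, less than s. Time had not fully dropped out, and I took my values as low.

The forecast gave 52%, 55% and 56%, a spread smaller than mine, and said “I expect J to edge out L in all three runs”.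

Winter, dusk and autumn gave J at 54.4%, 59.0% and 62.1%, with L at 34.1%, 31.3% and 29.4%.

    Q + X ⇌ X + E (K = 1.20, k = 1.10 × 10⁵ M⁻¹ h⁻¹)
    Z + G → X + J (k = 3280 M⁻¹ h⁻¹)
    Q + Z → D (k = 0.217 M⁻¹ h⁻¹)
    E → L (k = 0.210 h⁻¹)
    X + E ⇌ G (K = 24.2 M⁻¹, k = 9290 M⁻¹ h⁻¹)

In dusk, with 3.1% of Q left at 8.00 h and L, D and E as the remainder, N was 1.56, more than the 1.35 that s·b had given.

Take the flask like dusk but with 0.048 M of Z. There s·b is 0.539, below one, which puts J at 35.0% of the Q consumed. The computed flask holds 35.3% of J with 9.03% of Q left, which is 38.8%, and its L, at 43.7%, stands above J.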